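Two yields and one choice were asked of me, and a single earlier run had to answer them.

| flask | substrate | free catalyst | remark | time |
|---|---|---|---|---|
| dawn | 0.60 M | 2 mM | run made earlier |  |
| north | 0.40 M | 1.0 mM |  | 5.0 h |
| south | 0.40 M | 2.0 mM |  | 3.0 h |

dawn run (percent of the substrate charged)

| time / min | target / % | substrate / % |
|---|---|---|
| 8.00 | 4.1 | 94.3 |
| 15.0 | 8.4 | 92.6 |
| 25.0 | 10.9 | 88.7 |
| 40.0 | 15.5 | 85.0 |
| 60.0 | 17.2 | 83.2 |
| 120 | 19.6 | 81.4 |

(scatter of a reading: 0.5 percentage points)

- which of the two ends with the higher amount of target, in percent of the substrate charged ("neither" if they lie within 2 percentage points) (north / south / neither)
- target at the end, in percent of the substrate charged, north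
- target at the end, in percent of the substrate charged, south

- no earlier run changes the charge of free catalyst; that part of a forecast is a guess

**Equivalent time.** In dawn, target and substrate summed to 101% at the last reading, and the target had stalled. North had 150 min and south 180 min, both past dawn's last reading at 120 min. This is the equivalent time: a flask's time multiplied by its c(free catalyst) and divided by that of dawn, which assumes that progress goes with free catalyst and time together, and that assumption was a guess.

**My bracket.** If the stall was a balance between substrate and target (equilibrium), both flasks stood at dawn's 19.6%, which was my top for north and my floor for south. If free catalyst died with the clock, yield went with its charge, which put the floor for north at 9.80%. If free catalyst died after a fixed count of turnovers, dawn's amount of target spread over the smaller charge of south, which put its top at 29.4%. Dawn held one charge of free catalyst, so I could tighten no further by hand.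

**The forecast.** It said south, with 14% for north and 21% for south, both inside my bracket, on this ground: “Both death readings favour south, so I lean south, with wide ranges.”

**The result.** The flask gave neither: north, at equivalent time 150 min, reached 20.4% and south 20.5%, so north stood 0.80 percentage points above my top, which was a reading with scatter 0.5 points.

    substrate + free catalyst ⇌ catalyst intermediate (K = 0.530 /M, k = 239 /M/h)
    catalyst intermediate ⇌ free catalyst + target (K = 0.490 M, k = 5340 /h)

**Falling back.** North stalled through the falling back of both steps: without catalyst intermediate falling back to substrate and free catalyst it ended at 60.2%, and without free catalyst and target falling back to catalyst intermediate at 66.4%. North read at 80 min has an equivalent time of 40.0 min, where dawn read 15.5%, and that flask held 15.1% of target.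

The readings are calculated with made-up constants; noise was put on by code.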